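- The pitfall here is a flat curve: in the east run substrate stands at 83% and then 82%, which looks like a stop, yet target climbs from 2% to 6% over the same readings.

| setting | east | south-east | flask |
|---|---|---|---|
| substrate | 25 mM | 25 mM | 25 mM |
| partner | 27.5 mM | 27.5 mM | 27.5 mM |
| reagent | 27.5 mM | 18 mM | 27.5 mM |
| remark | the very flask that is asked about, followed so far | run made earlier |  |
| time |  |  | 4.0 h |

east run (percent of the substrate charged)

| time / min | substrate / % | target / % | open intermediate / % |
|---|---|---|---|
| 8.00 | 98 | 0 | 1 |
| 12.0 | 95 | 0 | 5 |
| 20.0 | 94 | 0 | 4 |
| 25.0 | 90 | 0 | 6 |
| 40.0 | 86 | 0 | 9 |
| 60.0 | 83 | 2 | 14 |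
| 90.0 | 82 | 6 | 15 |

south-east run (percent of the substrate charged)

| time / h | substrate / % | target / % | open intermediate / % |
|---|---|---|---|
| 0.250 | 97 | 0 | 6 |
| 0.333 | 95 | 0 | 6 |
| 0.500 | 91 | 1 | 7 |
| 0.833 | 93 | 2 | 9 |
| 1.33 | 89 | 0 | 9 |
| 2.00 | 84 | 5 | 8 |
| 3.00 | 85 | 6 | 10 |

(scatter of a reading: 1.5 percentage points)

- what is said of target includes idle adduct
- steps that have been proposed: 2 second intermediate -> homo product; reagent + target <-> idle adduct; substrate + reagent -> open intermediate; open intermediate + second intermediate -> target; reagent + partner -> second intermediate
- the reaction counts as stopped when no species that holds the substrate changes by six tenths of a point or more over the second half of the time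

* why nothing more happens at 4.0 h, or that something still does (it is still moving / the reagent has run out first / the partner has run out first / all of the substrate has reacted)
* part of the substrate gone at 4.0 h
* the target standing at 4.0 h, as a percentage of the substrate charged
* the open intermediate standing at 4.0 h, as a percentage of the substrate charged

- Here is the quick number you asked for. Substrate and partner compete for one reagent. Taking each of these two steps as first order in each of its two species, reagent cancels from the comparison.
- South-east substrate reads 84% and 85%, so take its 18 mM of reagent as reacted: on that assumption substrate took 3.75 mM and partner 14.3 mM.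
- The selectivity factor, the logarithm of the partner fraction left over that of the substrate fraction left, reads 4.49, with the scatter of those readings.
- Partner step over substrate step is this factor times partner over substrate. In the east flask this reckons to 4.94 at the start and to less at 90.0 min, 2.47.
- By then about 6.77 mM of reagent reckons to remain in the east flask. Counting that whole amount as reacted and split at that ratio, my own figure for substrate gone is 25.8%, a little above the forecast.
- The forecast says it is still moving, with 24% gone, 14% target and 10% open intermediate, on the ground that “the reagent tails off slowly”.
- In the flask at 4.0 h, it is still moving, with 26.7% gone, 15.2% target and 11.5% open intermediate.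

    2 second intermediate → homo product (k = 0.00446 M⁻¹ s⁻¹)
    reagent + target ⇌ idle adduct, settled at all times (K = 64.5 M⁻¹)
    substrate + reagent → open intermediate (k = 0.00288 M⁻¹ s⁻¹)
    open intermediate + second intermediate → target (k = 0.0103 M⁻¹ s⁻¹)
    reagent + partner → second intermediate (k = 0.0106 M⁻¹ s⁻¹)

- At 4.00 h the flask keeps less of its partner, 32%, than of its substrate, 73%, each of its own charge. The factor 4.49 times partner over substrate in mM then gives a rate ratio of 2.15; the computed ratio of the partner step to the substrate step in their use of reagent is 1.8, with 6.2% of the charged reagent left.
- In a neighbour flask, like this one but with 69 mM of reagent, partner stands at 1.05% of its charge at 4.00 h, and the factor 4.49 puts substrate at 36.2% of its charge. The computed substrate in that neighbour flask is 29.0%, so 71.0% has gone.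

All runs were computed with constants of no real substance, noise included.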